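Ring B (B1 carries the CH2 link to aromatic ring A, B3 is the dimethyl carbon, B5 carries the acetyl group; B2, B4 and B6 bear oxygen) is a 2-acylcyclohexane-1,3,5-trione, i.e. a folded 3,5,7-trioxooctanoate whose C2 (B3) has no hydrogen. The route therefore rests on the B4–B5 disconnection: one base-mediated Claisen closure of an open-chain triketo ester (methyl ester C1, dimethylated C2, ketones C3, C5 and C7, the 2,4,6-trimethoxybenzyl group on C4) forms ring B with its full substitution. Ring A stays a symmetric trimethyl ether until the end, when it is butanoylated and demethylated beside the new ketone.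

Key step: step 6

Remark: C4 of 9 and 11 is a stereocentre between two ketones; it forms as a racemate, epimerises through the enol and becomes the trigonal carbon B1 in 12, so no configuration is assigned. Compounds 11, 12, 14 and 15 are written as single enol tautomers of mixtures.

Step 1
Reactants: 1 2,4,6-trimethoxybenzaldehyde; 2 malonic acid
Product: 3 (E)-3-(2,4,6-trimethoxyphenyl)prop-2-enoic acid
Conditions: pyridine, piperidine (cat.), 100 °C; then aq. HCl
Reagents that add atoms: malonic acid (2), OC(=O)CC(O)=O
Why: Knoevenagel–Doebner condensation, in which malonate adds to the piperidine-activated aldehyde and the adduct loses water and CO2 in hot pyridine, which should give the conjugated acid as the thermodynamically preferred (E)-alkene even from this electron-rich, doubly ortho-substituted aldehyde.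

Step 2
Reactants: 3 (E)-3-(2,4,6-trimethoxyphenyl)prop-2-enoic acid
Product: 4 3-(2,4,6-trimethoxyphenyl)propanoic acid
Conditions: H2 (1 atm), Pd/C, EtOAc–MeOH, rt
Reagents that add atoms: none
Why: Heterogeneous catalytic hydrogenation of a conjugated C=C bond, under which the aryl methyl ethers and the carboxylic acid are inert.

Step 3
Reactants: 4 3-(2,4,6-trimethoxyphenyl)propanoic acid; 5 methyl 2-methylpropanoate
Product: 7 methyl 2,2-dimethyl-3-oxo-5-(2,4,6-trimethoxyphenyl)pentanoate, via acyl imidazole 6 (not isolated)
Conditions: CDI, THF, rt (gives 6); separately 5 (3.2 equiv), LiN(i-Pr)2 (3.1 equiv), THF, −78 °C; add 6, −78 → −30 °C; aq. NH4Cl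
Reagents that add atoms: methyl 2-methylpropanoate (5), COC(=O)C(C)C; 1,1'-carbonyldiimidazole, O=C(n1ccnc1)n1ccnc1 (imidazolyl group of 6 only)
Why: Crossed Claisen-type C-acylation of a lithium ester enolate by an acyl imidazole, chosen because this activation involves no chlorinating or Lewis-acidic electrophile that could attack the very electron-rich ring A, and because the new C2 is quaternary so the β-keto ester cannot enolise between its carbonyl groups and condense further.

Step 4
Reactants: 7 methyl 2,2-dimethyl-3-oxo-5-(2,4,6-trimethoxyphenyl)pentanoate; 8 1-acetyl-1H-benzotriazole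
Product: 9 methyl 2,2-dimethyl-3,5-dioxo-4-[(2,4,6-trimethoxyphenyl)methyl]hexanoate
Conditions: MgBr2·OEt2 (2.5 equiv), i-Pr2NEt (3 equiv), CH2Cl2, rt; then 1 M HCl
Reagents that add atoms: 1-acetyl-1H-benzotriazole (8), CC(=O)n1nnc2ccccc12
Why: Soft-enolisation C-acylation of a ketone, in which MgBr2 chelated by the C1 and C3 carbonyl groups acidifies the C4 methylene (the only enolisable position), the amine-generated magnesium enolate is acylated on carbon by the acylbenzotriazole, and the product is held as an unreactive magnesium diketonate that resists a second acylation.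

Step 5
Reactants: 9 methyl 2,2-dimethyl-3,5-dioxo-4-[(2,4,6-trimethoxyphenyl)methyl]hexanoate; 10 N-methoxy-N-methylacetamide
Product: 11 methyl 2,2-dimethyl-3,5,7-trioxo-4-[(2,4,6-trimethoxyphenyl)methyl]octanoate
Conditions: LiN(i-Pr)2 (2.3 equiv), THF, −78 °C; 10 (1.3 equiv), −78 → −40 °C; AcOH, −78 °C
Reagents that add atoms: N-methoxy-N-methylacetamide (10), CC(=O)N(C)OC
Why: Terminal acylation of a β-diketone dianion with a Weinreb amide, where after C4 only the C6 methyl can be deprotonated because C2 is quaternary, the more basic terminal carbanion attacks the amide, the chelated tetrahedral adduct survives until the cold acidic quench (no proton exchange or double acylation), and the low temperature should keep the dianion from attacking its own C1 ester.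

Step 6
Reactants: 11 methyl 2,2-dimethyl-3,5,7-trioxo-4-[(2,4,6-trimethoxyphenyl)methyl]octanoate
Product: 12 2-acetyl-3,5-dihydroxy-4,4-dimethyl-6-[(2,4,6-trimethoxyphenyl)methyl]cyclohexa-2,5-dien-1-one
Conditions: KOt-Bu (3.0 equiv), THF, 0 °C → rt (50 °C if slow); then cold 1 M HCl
Reagents that add atoms: none
Why: KOt-Bu deprotonates C6 (between the C5 and C7 ketones) and then C4 of 11; C6 of the resulting dienolate adds to the C1 ester carbonyl and the tetrahedral intermediate expels methoxide, forming the B4–B5 bond and ring B, which is at once deprotonated to its stabilised enolate. The closest known reaction is the Claisen (Dieckmann-type) cyclisation of 3,5,7-trioxoalkanoates to 2-acylcyclohexane-1,3,5-triones, the chemical model of acylphloroglucinol biosynthesis, applied here to a substrate with a quaternary C2. Ring B closes in a 6-(enolexo)-exo-trig mode, C6 reacting through its C6=C7 enolate with the ester C=O outside the new ring. No stereocentre is created, and the labile C4 centre of 11 becomes the trigonal carbon B1. The step needs C-acylation by C6 in preference to lactonisation through the C5 enolate oxygen, aldol closure and retro-Claisen cleavage beside the dimethyl carbon: C2 has no hydrogen, so the C2-to-C7 aldol is impossible, the alkoxide cannot ionise the C8 methyl, so the C8-to-C3 aldol does not start, C3 is masked inside the C3–C5 enolate and shielded by the neighbouring quaternary carbon, and the two methyl groups favour the folded chain. O-acylation is reversible under alkoxide whereas the strongly acidic product is removed as its anion, so the equilibria should drain into 12, which cold dilute acid releases.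

Step 7
Reactants: 12 2-acetyl-3,5-dihydroxy-4,4-dimethyl-6-[(2,4,6-trimethoxyphenyl)methyl]cyclohexa-2,5-dien-1-one; 13 butanoyl chloride
Product: 14 2-acetyl-6-[(3-butanoyl-2,4,6-trimethoxyphenyl)methyl]-3,5-dihydroxy-4,4-dimethylcyclohexa-2,5-dien-1-one
Conditions: 13 (1.5 equiv), TiCl4 (3.5 equiv), CH2Cl2, −20 °C → rt; 1 M HCl; then NaHCO3, MeOH–H2O, rt; HCl
Reagents that add atoms: butanoyl chloride (13), CCCC(=O)Cl
Why: Friedel–Crafts acylation of a 1,3,5-trimethoxyarene, in which the two free positions of ring A are equivalent and each is ortho, ortho and para to a methoxy group, so mono-acylation should be fast and regiochemically unambiguous, the new ketone deactivates the ring against a second acylation, ring B (held as a titanium chelate) offers no free carbon nucleophile, and any enol butanoate is cleaved in the bicarbonate wash.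

Step 8
Reactants: 14 2-acetyl-6-[(3-butanoyl-2,4,6-trimethoxyphenyl)methyl]-3,5-dihydroxy-4,4-dimethylcyclohexa-2,5-dien-1-one
Product: 15 2-acetyl-6-[(3-butanoyl-2,4-dihydroxy-6-methoxyphenyl)methyl]-3,5-dihydroxy-4,4-dimethylcyclohexa-2,5-dien-1-one
Conditions: BCl3 (8 equiv), CH2Cl2, −78 °C → rt; ice–water
Reagents that add atoms: none
Why: Chelation-controlled aryl methyl ether cleavage, in which BCl3 bound to the butanoyl oxygen reaches only the two methoxy groups ortho to the ketone and removes their methyl groups as chloromethane through six-membered aryloxyboron chelates, whereas the methoxy group para to the ketone cannot chelate and should be kept (the slower second cleavage is the reason for excess reagent and room temperature).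

Compound list
1 | 2,4,6-trimethoxybenzaldehyde | COc1cc(OC)c(C=O)c(OC)c1 | starting material
2 | malonic acid | OC(=O)CC(O)=O | starting material
3 | (E)-3-(2,4,6-trimethoxyphenyl)prop-2-enoic acid | COc1cc(OC)c(/C=C/C(O)=O)c(OC)c1 | intermediate
4 | 3-(2,4,6-trimethoxyphenyl)propanoic acid | COc1cc(OC)c(CCC(O)=O)c(OC)c1 | intermediate
5 | methyl 2-methylpropanoate | COC(=O)C(C)C | starting material
6 | 1-(1H-imidazol-1-yl)-3-(2,4,6-trimethoxyphenyl)propan-1-one | COc1cc(OC)c(CCC(=O)n2ccnc2)c(OC)c1 | intermediate (not isolated)
7 | methyl 2,2-dimethyl-3-oxo-5-(2,4,6-trimethoxyphenyl)pentanoate | COC(=O)C(C)(C)C(=O)CCc1c(OC)cc(OC)cc1OC | intermediate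
8 | 1-acetyl-1H-benzotriazole | CC(=O)n1nnc2ccccc12 | starting material
9 | methyl 2,2-dimethyl-3,5-dioxo-4-[(2,4,6-trimethoxyphenyl)methyl]hexanoate | COC(=O)C(C)(C)C(=O)C(Cc1c(OC)cc(OC)cc1OC)C(C)=O | intermediate
10 | N-methoxy-N-methylacetamide | CC(=O)N(C)OC | starting material
11 | methyl 2,2-dimethyl-3,5,7-trioxo-4-[(2,4,6-trimethoxyphenyl)methyl]octanoate | COC(=O)C(C)(C)C(=O)C(Cc1c(OC)cc(OC)cc1OC)C(=O)CC(C)=O | intermediate
12 | 2-acetyl-3,5-dihydroxy-4,4-dimethyl-6-[(2,4,6-trimethoxyphenyl)methyl]cyclohexa-2,5-dien-1-one | COc1cc(OC)c(CC2=C(O)C(C)(C)C(O)=C(C(C)=O)C2=O)c(OC)c1 | intermediate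
13 | butanoyl chloride | CCCC(=O)Cl | starting material
14 | 2-acetyl-6-[(3-butanoyl-2,4,6-trimethoxyphenyl)methyl]-3,5-dihydroxy-4,4-dimethylcyclohexa-2,5-dien-1-one | CCCC(=O)c1c(OC)cc(OC)c(CC2=C(O)C(C)(C)C(O)=C(C(C)=O)C2=O)c1OC | intermediate
15 | 2-acetyl-6-[(3-butanoyl-2,4-dihydroxy-6-methoxyphenyl)methyl]-3,5-dihydroxy-4,4-dimethylcyclohexa-2,5-dien-1-one | CCCC(=O)c1c(O)cc(OC)c(CC2=C(O)C(C)(C)C(O)=C(C(C)=O)C2=O)c1O | target

Total step count: 8. Longest linear sequence: 8 steps (1 to 15).

Steps most likely to fail

Step 5. Once the C6 carbanion of the dianion exists, it sits six atoms from the C1 ester and may close ring B before the amide is attacked (premature Claisen closure to the acetyl-free ring), or the second deprotonation may stay incomplete. The fallback sets out from 7 and comes back at 11; it brings in C5 to C8 as one masked piece on C4, so that no terminal carbanion ever coexists with the ester. (2-Methyl-1,3-dioxolan-2-yl)acetic acid and CDI in THF should give the acyl imidazole 1-(1H-imidazol-1-yl)-2-(2-methyl-1,3-dioxolan-2-yl)ethan-1-one F1. The lithium enolate of 7 (LiN(SiMe3)2, 2.1 equiv, THF, −78 °C) is C-acylated by it to the ketal-protected diketone methyl 2,2-dimethyl-6-(2-methyl-1,3-dioxolan-2-yl)-3,5-dioxo-4-[(2,4,6-trimethoxyphenyl)methyl]hexanoate F2. Brief treatment with 1 M HCl in THF at room temperature should remove the dioxolane and give 11.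

Step 6. The C6 carbon of the diketonate may be too weak a nucleophile for the hindered ester, so that the chain diverts into O-acylation (enol lactone), fragments by retro-Claisen attack of alkoxide, or dehydrates to a pyranone during acidic work-up. The fallback sets out from 9 and comes back at 12; it closes ring B before the acetyl group is present, using the far more nucleophilic terminal carbanion. Treatment of 9 with LiN(i-Pr)2 (2.2 equiv) in THF, −78 °C → rt, should bring about the same C6-to-C1 Claisen closure and give 2,2-dimethyl-4-[(2,4,6-trimethoxyphenyl)methyl]cyclohexane-1,3,5-trione F3. Acetyl chloride and Et3N in CH2Cl2 convert it into the enol ester 5-hydroxy-6,6-dimethyl-3-oxo-4-[(2,4,6-trimethoxyphenyl)methyl]cyclohexa-1,4-dien-1-yl acetate F4. Catalytic 4-(dimethylamino)pyridine then shifts the acetyl group from oxygen to carbon, onto the only ring carbon that still bears hydrogen, which gives 12.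

Step 7. The acid chloride may acylate the enol oxygens of ring B and the triketone may sequester the Lewis acid, which would stall the arene acylation, or the strongly acidic medium may cleave the bond between ring A and the CH2 link by ipso attack. The fallback sets out from 12 and comes back at 14; it is a Houben–Hoesch acylation, which uses no acyl chloride and a weaker Lewis acid. Butanenitrile, ZnCl2 and dry HCl in Et2O–CH2Cl2 at 0 °C should convert ring A into the ketimine 2-acetyl-6-{[3-(butanimidoyl)-2,4,6-trimethoxyphenyl]methyl}-3,5-dihydroxy-4,4-dimethylcyclohexa-2,5-dien-1-one F5, collected as its hydrochloride, and warming in water hydrolyses it to 14.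

Further compounds
F1 | step 5 | 1-(1H-imidazol-1-yl)-2-(2-methyl-1,3-dioxolan-2-yl)ethan-1-one | CC1(CC(=O)n2ccnc2)OCCO1
F2 | step 5 | methyl 2,2-dimethyl-6-(2-methyl-1,3-dioxolan-2-yl)-3,5-dioxo-4-[(2,4,6-trimethoxyphenyl)methyl]hexanoate | COC(=O)C(C)(C)C(=O)C(Cc1c(OC)cc(OC)cc1OC)C(=O)CC1(C)OCCO1
F3 | step 6 | 2,2-dimethyl-4-[(2,4,6-trimethoxyphenyl)methyl]cyclohexane-1,3,5-trione | COc1cc(OC)c(CC2C(=O)CC(=O)C(C)(C)C2=O)c(OC)c1
F4 | step 6 | 5-hydroxy-6,6-dimethyl-3-oxo-4-[(2,4,6-trimethoxyphenyl)methyl]cyclohexa-1,4-dien-1-yl acetate | COc1cc(OC)c(CC2=C(O)C(C)(C)C(OC(C)=O)=CC2=O)c(OC)c1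
F5 | step 7 | 2-acetyl-6-{[3-(butanimidoyl)-2,4,6-trimethoxyphenyl]methyl}-3,5-dihydroxy-4,4-dimethylcyclohexa-2,5-dien-1-one | CCCC(=N)c1c(OC)cc(OC)c(CC2=C(O)C(C)(C)C(O)=C(C(C)=O)C2=O)c1OC
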